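We will judge the options against a ceiling, and what stays open is how far below it each one ends.

| flask | starting material | coupling partner | second substrate | temperature | remark | time |
|---|---|---|---|---|---|---|
| east | 2.1 M | 2.31 M | 0.42 M | 70 °C | the very flask that is asked about, followed so far |  |
| south-west | 2.1 M | 2.31 M | 0.42 M | 55 °C | run made earlier |  |
| flask | 2.1 M | 2.31 M | 0.420 M | 70 °C |  | 5.0 h |

| run | time / h | target / % |
|---|---|---|
| east | 0.417 | 34.1 |
| east | 1.00 | 54.0 |
| east | 2.00 | 68.2 |
| east | 5.00 | 81.1 |
| south-west | 0.833 | 21.3 |
| south-west | 2.00 | 37.2 |
| south-west | 4.00 | 53.3 |
| south-west | 10.0 | 71.4 |

(standard deviation of a reading: 0.3 percentage points)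

- oak: at 5.0 h raise the temperature by 25 K, then wait 5.0 h
- ash: at 5.0 h take out 90% of the target then present, then wait 5.0 h
- cedar: change nothing and wait 5.0 h more

* target, in percent of the starting material first charged, at 5.0 h
* the option that brings most further target ("none" if no option brings more than 2 percentage points) (oak / ash / cedar / none)
* target present, with what was taken out counted in, in percent of the starting material first charged, after ash
* target present, with what was taken out counted in, in percent of the starting material first charged, after cedar

- target that was removed still counts
- the numbers in the tables scatter by 0.3 percentage points (one standard deviation)

Suppose the second substrate takes coupling partner one for one, and each target takes one more. Then the coupling partner left over for the target is 1.89 M, less than the starting material, so for the target it is the limiting reagent. That gives the ceiling, the largest share of the starting material that can become target: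

ceiling = (coupling partner − second substrate) / starting material = 90.0%

The last east reading, 81.1%, is our crude bound from below, which leaves a gap of 8.9 percentage points. We reckon this gap and leave the rest. Once the second substrate has taken its share, the gap shrinks each hour by a part proportional to the starting material left, which falls from 18.9% towards 10.0%. With y for the target, ln[(1−y)/(ceiling−y)] then climbs in a straight line, and the east readings give this slope between 2.00 h and 5.00 h:

slope = 0.125 /h

Slowest closing, at the slope itself, gives the tighter bound from below; fastest closing, with the starting material held at its present share, gives the one from above:

cedar: from 85.2% to 87.3%

Ash gets the same bracket, provided target does not slow its own making. South-west at 4.00 h reads 53.3% and east at 1.00 h reads 54.0%, so the clock runs about 4 times faster in east. Oak's 25 K is a bigger step than the one between the two runs, so, if the clock gains at least that factor, the same slowest closing puts oak at 89.3% or more, above the cedar bracket.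

The forecast reasoned: “So the second substrate eats the coupling partner”. It gave 81.1% (80.6% to 81.6%) for now and oak as best. For ash it gave 86% (84% to 88.5%) and for cedar 86% (84% to 88%); that central cedar value stands inside our bracket.

The flask gives 81.3% now and 86.8% after cedar, the same 86.8% after ash, and oak is best with 8.7 points against 5.5 points.

    second substrate + coupling partner → second product (k = 6.00 × 10⁻⁴ /M/s, Ea = 77.0 kJ/mol)
    starting material + coupling partner → target (k = 1.70 × 10⁻⁴ /M/s, Ea = 89.0 kJ/mol)
    starting material → decomposition product (k = 8.60 × 10⁻⁸ /s, Ea = 120 kJ/mol)
    (constants at 70 °C)

Left to 50.0 h, the flask stands at 90.0%, level with the ceiling. In the neighbour flask charged with 0.84 M of starting material, the same ratio of coupling partner less second substrate to starting material is 2.25, above one, so its ceiling is its whole charge. It reaches 97.8% at 5.00 h, with 46% of its coupling partner still free.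

The data were generated by integration with constants of no real substance; the scatter is artificial.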